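**Retrosynthetic overview**

1. Target 26 ⇒ tetramethyl ether 25 (cleavage of four ArOMe) ⇒ aryl chloride 23 + 2,4-dimethoxystyrene 24 (Heck at C6–Cl).
2. Feature (unprimed = styryl-bearing dihydrobenzofuran, primed = the other): C2 and C2′ carry a 4-hydroxyphenyl next to the diarylmethine carbons C3 and C3′, and the benzo rings fused at C3a–C7a and C3a′–C7a′ are 2-substituted resorcinols (O1 and 4-OH, O1′ and 4′-OH, equivalent before closure). The core is therefore a constitutional isomer of a flat bis(triarylethylene).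
3. Key disconnection: O1–C2 and O1′–C2′ (with the hydrogens on C3 and C3′) ⇒ hexaphenol 20 (E/Z mixture). Both dihydrofuran rings and all four stereocentres form in this one isomerisation, in either order.
4. 20 ⇒ bis(diaryl ketone) 12 + benzyl chloride 15 (double benzyl Grignard addition, dehydration, non-acidic MOM removal).
5. 12 ⇒ two directed ortho-lithiations (lithiated acetal 5 + aldehyde 6, then lithiated 2 + aldehyde 9), then oxidation.

Key step: step 12

Assumption: 2,4-dimethoxystyrene (24) is taken as a purchasable, stabilised styrene, and the hand of the acid catalyst that gives the 3S,3′S sense cannot be predicted and is fixed by a preliminary screen.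

**Route**

Step 1
Reactants: 1 5-chlororesorcinol
Product: 2 1-chloro-3,5-bis(methoxymethoxy)benzene
Conditions: MOMCl (2.5 equiv), i-Pr2NEt, CH2Cl2, 0 °C → rt
Reagents that add atoms: chloromethyl methyl ether, COCCl
Why: Base-mediated O-alkylation (MOM ether formation) of both phenols gives groups that survive organolithium and Grignard reagents and direct the later ortho-lithiation to the carbon between them.

Step 2
Reactants: 3 3,5-dihydroxybenzaldehyde
Product: 4 3,5-bis(methoxymethoxy)benzaldehyde
Conditions: MOMCl (2.5 equiv), i-Pr2NEt, CH2Cl2, 0 °C → rt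
Reagents that add atoms: chloromethyl methyl ether, COCCl
Why: The same MOM ether formation protects both phenols, and the two OMOM groups later direct lithiation to C4 of this ring.

Step 3
Reactants: 4 3,5-bis(methoxymethoxy)benzaldehyde
Product: 5 1-(dimethoxymethyl)-3,5-bis(methoxymethoxy)benzene
Conditions: HC(OMe)3, MeOH, PPTS (cat.), rt; Et3N quench
Reagents that add atoms: trimethyl orthoformate, COC(OC)OC
Why: Acid-catalysed acetalisation with the orthoformate as water scavenger masks the aldehyde against n-BuLi, and the catalytic pyridinium acid at room temperature should leave the aryl MOM ethers intact.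

Step 4
Reactants: 5 1-(dimethoxymethyl)-3,5-bis(methoxymethoxy)benzene; 6 3,5-dimethoxybenzaldehyde
Product: 9 4-[(3,5-dimethoxyphenyl)(hydroxy)methyl]-3,5-bis(methoxymethoxy)benzaldehyde (racemic), via 4-lithio acetal 7 (not isolated), via acetal carbinol 8 (not isolated)
Conditions: n-BuLi, THF, 0 °C; 6, −78 → 0 °C; then 1 M aq. HCl (pH 2), rt, 30 min
Reagents that add atoms: water, O
Why: Directed ortho-metalation takes place at C4 between the two cooperating OMOM groups, the aryllithium adds 1,2 to aldehyde 6, and the brief dilute-acid quench hydrolyses only the dimethyl acetal; the carbinol centre forms racemic and is erased in step 6.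

Step 5
Reactants: 2 1-chloro-3,5-bis(methoxymethoxy)benzene; 9 4-[(3,5-dimethoxyphenyl)(hydroxy)methyl]-3,5-bis(methoxymethoxy)benzaldehyde
Product: 11 [4-chloro-2,6-bis(methoxymethoxy)phenyl]{4-[(3,5-dimethoxyphenyl)(hydroxy)methyl]-3,5-bis(methoxymethoxy)phenyl}methanol (diastereomer mixture), via aryllithium 10 (not isolated)
Conditions: 2 (2.4 equiv), n-BuLi (2.3 equiv), THF, 0 °C; then 9, −78 → 0 °C; aq. NH4Cl
Reagents that add atoms: none
Why: Directed ortho-metalation of 2 between its OMOM groups (meta to chlorine, so neither exchange nor aryne formation interferes) is followed by 1,2-addition to the aldehyde of 9, one equivalent of aryllithium being spent on the free hydroxyl and returning 2; the new carbinol centre is unselective and is erased in step 6.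

Step 6
Reactants: 11 the bis(diarylmethanol)
Product: 12 [4-chloro-2,6-bis(methoxymethoxy)phenyl][4-(3,5-dimethoxybenzoyl)-3,5-bis(methoxymethoxy)phenyl]methanone
Conditions: Dess–Martin periodinane (3 equiv), CH2Cl2, rt
Reagents that add atoms: none
Why: Dess–Martin oxidation converts both hindered diarylmethanols into diaryl ketones under near-neutral conditions that leave the MOM ethers and the aryl chloride alone.

Step 7
Reactants: 13 4-hydroxybenzyl alcohol
Product: 14 4-(methoxymethoxy)benzyl alcohol
Conditions: MOMCl (1.05 equiv), K2CO3, acetone, 0 °C → rt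
Reagents that add atoms: chloromethyl methyl ether, COCCl
Why: Williamson-type O-alkylation under carbonate base deprotonates only the phenol, so the benzylic alcohol stays free.

Step 8
Reactants: 14 4-(methoxymethoxy)benzyl alcohol
Product: 15 4-(methoxymethoxy)benzyl chloride
Conditions: MsCl, 2,4,6-collidine, LiCl, DMF, 0 °C
Reagents that add atoms: lithium chloride, [Li+].[Cl-]
Why: Mesylation and in situ chloride displacement (Collington–Meyers chlorination) under collidine buffering gives the benzylic chloride without exposing the MOM ether to acid.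

Step 9
Reactants: 12 the bis(diaryl ketone); 15 4-(methoxymethoxy)benzyl chloride
Product: 17 bis(tertiary carbinol) in which each ketone carbon of 12 now carries OH and a 4-(methoxymethoxy)benzyl group (diastereomer mixture), via benzylic Grignard reagent 16 (not isolated)
Conditions: 15 (4 equiv), Mg, THF, 0 °C, slow addition; then 12, LaCl3·2LiCl, THF, 0 °C → rt; aq. NH4Cl
Reagents that add atoms: none
Why: Grignard formation and double 1,2-addition to the two diaryl ketones, which have no α-hydrogens to enolise, should proceed with the lanthanum salt assisting attack on the hindered carbonyls; the two carbinol centres form unselectively and are erased in step 10.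

Step 10
Reactants: 17 the bis(tertiary carbinol)
Product: 18 hexakis-MOM bis(triarylethylene) (E/Z mixture at both alkenes)
Conditions: Burgess reagent (3 equiv), toluene, 50 °C
Reagents that add atoms: none
Why: Burgess dehydration of the two tertiary benzylic alcohols runs under neutral conditions, and since the only β-hydrogens are the benzylic CH2 groups both triarylethylenes form regiospecifically, their E/Z ratio being immaterial.

Step 11
Reactants: 18 hexakis-MOM bis(triarylethylene)
Product: 20 5-chloro-2-{1-[4-(1-(3,5-dimethoxyphenyl)-2-(4-hydroxyphenyl)ethenyl)-3,5-dihydroxyphenyl]-2-(4-hydroxyphenyl)ethenyl}benzene-1,3-diol (hexaphenol, E/Z mixture), via hexakis(trimethylsilyl) ether 19 (not isolated)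
Conditions: TMSOTf (12 equiv), 2,2′-bipyridyl (18 equiv), MeCN, 0 °C → rt; then H2O, rt; pH 7 work-up under Ar, used at once
Reagents that add atoms: none
Why: Non-acidic cleavage of aryl MOM ethers by the silyl triflate–bipyridyl pair turns each ArOMOM into ArOSiMe3 and releases the phenol on hydrolysis, so that no strong protic acid meets the free hydroxystilbene units and ring closure is kept for step 12.

Step 12
Reactants: 20 the hexaphenolic bis(triarylethylene)
Product: 23 (2S,3S)-6-chloro-3-[(2S,3S)-3-(3,5-dimethoxyphenyl)-4-hydroxy-2-(4-hydroxyphenyl)-2,3-dihydrobenzofuran-6-yl]-2-(4-hydroxyphenyl)-2,3-dihydrobenzofuran-4-ol, via ring-A-closed mono-dihydrobenzofuran 21 (not isolated), via ring-B-closed mono-dihydrobenzofuran 22 (not isolated)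
Conditions: confined chiral imidodiphosphorimidate (IDPi) Brønsted acid (10 mol %, enantiomer chosen for the 3S sense), CH2Cl2/MTBE, 4 Å MS, −20 °C → rt, 0.02 M, Ar; Et3N quench
Reagents that add atoms: none
Why: Proposed new method: the acid, hydrogen-bonded to a 4-hydroxyl, protonates each alkene at its diaryl carbon (C3 and C3′, in either order), so that the 4-hydroxystyrene becomes a p-quinone methide/benzylic cation at C2 (C2′) paired with the chiral anion, and both alkene geometries collapse to one ion pair; the closest known reactions are the confined-acid-catalysed asymmetric intramolecular hydroalkoxylation of alkenes and the Brønsted-acid activation of 4-hydroxystyrenes as p-quinone methides. Ring A closes by 5-exo-trig oxa-1,6-addition of an ortho hydroxyl of the chlororesorcinol ring to C2 (O1–C2), and ring B closes the same way from an ortho hydroxyl of the central resorcinol onto C2′ (O1′–C2′). C3 and C3′ are set by enantiofacial C-protonation inside the catalyst pocket (catalyst control at each alkene, the two sites being remote), and C2 and C2′ are set relative to them by anti addition of the aryloxy oxygen, backed by reversible ionisation of the 4-hydroxybenzylic C2–O bond, which funnels any cis ring to the more stable trans ring. The step needs protonation at the diaryl carbon and not at CH, together with facial selectivity: protonation at CH gives an o-quinone-methide-type diarylmethyl cation whose only ring closure would be four-membered, so it returns to the alkene, and the two ortho hydroxyls of each resorcinol are homotopic, so closure has no regiochemical choice. Two catalyst-controlled events should raise the enantiomeric purity of the homochiral 2S,3S,2′S,3′S product, the mismatched combination appearing as a separable diastereomer.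

Step 13
Reactants: 23 the chloro bis-dihydrobenzofuran; 24 2,4-dimethoxystyrene
Product: 25 (2S,3S)-6-[(E)-2-(2,4-dimethoxyphenyl)ethenyl]-3-[(2S,3S)-3-(3,5-dimethoxyphenyl)-4-hydroxy-2-(4-hydroxyphenyl)-2,3-dihydrobenzofuran-6-yl]-2-(4-hydroxyphenyl)-2,3-dihydrobenzofuran-4-ol
Conditions: Pd2(dba)3 (2.5 mol %), [HP(t-Bu)3]BF4 (10 mol %), Cy2NMe, 1,4-dioxane, 90 °C, degassed
Reagents that add atoms: none
Why: Mizoroki–Heck reaction of the aryl chloride under a bulky trialkylphosphine–palladium catalyst with an amine base should give β-arylation of the styrene and, after syn β-hydride elimination, the E-stilbene, without touching the four stereocentres.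

Step 14
Reactants: 25 the tetramethyl ether
Product: 26 (2S,3S)-3-[(2S,3S)-3-(3,5-dihydroxyphenyl)-4-hydroxy-2-(4-hydroxyphenyl)-2,3-dihydrobenzofuran-6-yl]-6-[(E)-2-(2,4-dihydroxyphenyl)ethenyl]-2-(4-hydroxyphenyl)-2,3-dihydrobenzofuran-4-ol (target)
Conditions: BBr3 (12 equiv), CH2Cl2, −78 → 0 °C; MeOH, then aq. NaHCO3
Reagents that add atoms: none
Why: Boron tribromide ether cleavage removes the four aryl methyl ethers at low temperature, and because the trans rings are the stable isomers a reversible ionisation of C2–O or C2′–O could only re-close to the same configuration, C3 and C3′ being untouched.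

**Compound list**

1 | 5-chlororesorcinol | Oc1cc(O)cc(Cl)c1 | starting material
2 | 1-chloro-3,5-bis(methoxymethoxy)benzene | COCOc1cc(Cl)cc(OCOC)c1 | intermediate
3 | 3,5-dihydroxybenzaldehyde | O=Cc1cc(O)cc(O)c1 | starting material
4 | 3,5-bis(methoxymethoxy)benzaldehyde | COCOc1cc(C=O)cc(OCOC)c1 | intermediate
5 | 1-(dimethoxymethyl)-3,5-bis(methoxymethoxy)benzene | COCOc1cc(C(OC)OC)cc(OCOC)c1 | intermediate
6 | 3,5-dimethoxybenzaldehyde | COc1cc(C=O)cc(OC)c1 | starting material
7 | [4-(dimethoxymethyl)-2,6-bis(methoxymethoxy)phenyl]lithium | [Li]c1c(OCOC)cc(C(OC)OC)cc1OCOC | intermediate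
8 | [4-(dimethoxymethyl)-2,6-bis(methoxymethoxy)phenyl](3,5-dimethoxyphenyl)methanol (racemic) | COCOc1cc(C(OC)OC)cc(OCOC)c1C(O)c1cc(OC)cc(OC)c1 | intermediate
9 | 4-[(3,5-dimethoxyphenyl)(hydroxy)methyl]-3,5-bis(methoxymethoxy)benzaldehyde (racemic) | COCOc1cc(C=O)cc(OCOC)c1C(O)c1cc(OC)cc(OC)c1 | intermediate
10 | [4-chloro-2,6-bis(methoxymethoxy)phenyl]lithium | [Li]c1c(OCOC)cc(Cl)cc1OCOC | intermediate
11 | [4-chloro-2,6-bis(methoxymethoxy)phenyl]{4-[(3,5-dimethoxyphenyl)(hydroxy)methyl]-3,5-bis(methoxymethoxy)phenyl}methanol (diastereomer mixture) | COCOc1cc(Cl)cc(OCOC)c1C(O)c1cc(OCOC)c(C(O)c2cc(OC)cc(OC)c2)c(OCOC)c1 | intermediate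
12 | [4-chloro-2,6-bis(methoxymethoxy)phenyl][4-(3,5-dimethoxybenzoyl)-3,5-bis(methoxymethoxy)phenyl]methanone | COCOc1cc(Cl)cc(OCOC)c1C(=O)c1cc(OCOC)c(C(=O)c2cc(OC)cc(OC)c2)c(OCOC)c1 | intermediate
13 | 4-hydroxybenzyl alcohol | OCc1ccc(O)cc1 | starting material
14 | 4-(methoxymethoxy)benzyl alcohol | COCOc1ccc(CO)cc1 | intermediate
15 | 4-(methoxymethoxy)benzyl chloride | COCOc1ccc(CCl)cc1 | intermediate
16 | [4-(methoxymethoxy)benzyl]magnesium chloride | COCOc1ccc(C[Mg]Cl)cc1 | intermediate
17 | 1-[4-chloro-2,6-bis(methoxymethoxy)phenyl]-1-{4-[1-(3,5-dimethoxyphenyl)-1-hydroxy-2-(4-(methoxymethoxy)phenyl)ethyl]-3,5-bis(methoxymethoxy)phenyl}-2-[4-(methoxymethoxy)phenyl]ethanol (diastereomer mixture) | COCOc1cc(Cl)cc(OCOC)c1C(O)(Cc1ccc(OCOC)cc1)c1cc(OCOC)c(C(O)(Cc2ccc(OCOC)cc2)c2cc(OC)cc(OC)c2)c(OCOC)c1 | intermediate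
18 | hexakis-MOM bis(triarylethylene): the bis-alkene from 17 by loss of two H2O (E/Z mixture at both alkenes) | COCOc1cc(Cl)cc(OCOC)c1C(=Cc1ccc(OCOC)cc1)c1cc(OCOC)c(C(=Cc2ccc(OCOC)cc2)c2cc(OC)cc(OC)c2)c(OCOC)c1 | intermediate
19 | hexakis(trimethylsilyl) ether of 20 (E/Z mixture) | C[Si](C)(C)Oc1cc(Cl)cc(O[Si](C)(C)C)c1C(=Cc1ccc(O[Si](C)(C)C)cc1)c1cc(O[Si](C)(C)C)c(C(=Cc2ccc(O[Si](C)(C)C)cc2)c2cc(OC)cc(OC)c2)c(O[Si](C)(C)C)c1 | intermediate
20 | 5-chloro-2-{1-[4-(1-(3,5-dimethoxyphenyl)-2-(4-hydroxyphenyl)ethenyl)-3,5-dihydroxyphenyl]-2-(4-hydroxyphenyl)ethenyl}benzene-1,3-diol (E/Z mixture) | Oc1cc(Cl)cc(O)c1C(=Cc1ccc(O)cc1)c1cc(O)c(C(=Cc2ccc(O)cc2)c2cc(OC)cc(OC)c2)c(O)c1 | intermediate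
21 | (2S,3S)-6-chloro-2-(4-hydroxyphenyl)-3-aryl-2,3-dihydrobenzofuran-4-ol with the second triarylethylene still open (ring A closed) | Oc1ccc([C@H]2Oc3cc(Cl)cc(O)c3[C@@H]2c2cc(O)c(C(=Cc3ccc(O)cc3)c3cc(OC)cc(OC)c3)c(O)c2)cc1 | intermediate
22 | (2S,3S)-3-(3,5-dimethoxyphenyl)-2-(4-hydroxyphenyl)-2,3-dihydrobenzofuran-4-ol carrying at C6 the still open chlororesorcinol triarylethylene (ring B closed) | Oc1cc(Cl)cc(O)c1C(=Cc1ccc(O)cc1)c1cc(O)c2c(c1)O[C@H](c1ccc(O)cc1)[C@H]2c1cc(OC)cc(OC)c1 | intermediate
23 | (2S,3S)-6-chloro-3-[(2S,3S)-3-(3,5-dimethoxyphenyl)-4-hydroxy-2-(4-hydroxyphenyl)-2,3-dihydrobenzofuran-6-yl]-2-(4-hydroxyphenyl)-2,3-dihydrobenzofuran-4-ol (both rings trans) | Oc1ccc([C@H]2Oc3cc(Cl)cc(O)c3[C@@H]2c2cc(O)c3c(c2)O[C@H](c2ccc(O)cc2)[C@H]3c2cc(OC)cc(OC)c2)cc1 | intermediate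
24 | 2,4-dimethoxystyrene | C=Cc1ccc(OC)cc1OC | starting material
25 | (2S,3S)-6-[(E)-2-(2,4-dimethoxyphenyl)ethenyl]-3-[(2S,3S)-3-(3,5-dimethoxyphenyl)-4-hydroxy-2-(4-hydroxyphenyl)-2,3-dihydrobenzofuran-6-yl]-2-(4-hydroxyphenyl)-2,3-dihydrobenzofuran-4-ol | Oc1ccc([C@H]2Oc3cc(/C=C/c4ccc(OC)cc4OC)cc(O)c3[C@@H]2c2cc(O)c3c(c2)O[C@H](c2ccc(O)cc2)[C@H]3c2cc(OC)cc(OC)c2)cc1 | intermediate
26 | (2S,3S)-3-[(2S,3S)-3-(3,5-dihydroxyphenyl)-4-hydroxy-2-(4-hydroxyphenyl)-2,3-dihydrobenzofuran-6-yl]-6-[(E)-2-(2,4-dihydroxyphenyl)ethenyl]-2-(4-hydroxyphenyl)-2,3-dihydrobenzofuran-4-ol | Oc1ccc([C@H]2Oc3cc(/C=C/c4ccc(O)cc4O)cc(O)c3[C@@H]2c2cc(O)c3c(c2)O[C@H](c2ccc(O)cc2)[C@H]3c2cc(O)cc(O)c2)cc1 | target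

**Step count**

Total: 14 steps. Longest linear sequence: 11 steps (3 → 4 → 5 → 9 → 11 → 12 → 17 → 18 → 20 → 23 → 25 → 26).

**Steps most likely to fail**

Step 12 (proposed new method). The C-protonation may show poor facial discrimination, giving low enantio- and diastereocontrol. The methide may also be intercepted intermolecularly (Friedel–Crafts oligomerisation) because the hexaphenol dissolves poorly in non-coordinating solvents, or the product may slowly revert and lose configuration at C3/C3′ on long exposure to the acid. The fallback uses known chemistry and sets out from 20. An achiral Brønsted acid (p-TsOH·H2O, MeCN or EtOAc, rt) should effect the same hydroalkoxylation without absolute control. It should give the trans,trans products as two racemic diastereomers: the like pair, made of 23 and its (2R,3R,2′R,3′R) enantiomer F1, and the unlike pair, made of the (2S,3S,2′R,3′R) isomer F2 and the (2R,3R,2′S,3′S) isomer F3. The diastereomers would be separated by chromatography, and the like pair resolved by preparative chiral-phase SFC. This costs material throughput and comes back to the route at 23.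

Step 11. The silyl triflate, or the pyridinium triflate present during hydrolysis, may trigger premature, racemic ring closure or cationic oligomerisation of the electron-rich alkenes, or the six hindered acetals may be removed incompletely. The fallback sets out from 12 and exchanges the acetals for allyl ethers before any alkene exists. HCl in MeOH/THF should give the tetraphenolic bis-ketone F4, and allyl bromide with K2CO3 in DMF the tetra-allyl ether F5. In parallel, 13 with allyl bromide and K2CO3 should give 4-(allyloxy)benzyl alcohol F6, chlorinated as in step 8 to 4-(allyloxy)benzyl chloride F7 and converted with magnesium into the Grignard reagent F8. Addition of F8 to F5 as in step 9 should give the bis-carbinol F9, and Burgess dehydration the hexa-allyl bis(triarylethylene) F10. Palladium(0)-catalysed deallylation (Pd(PPh3)4, morpholine, THF, rt; Tsuji–Trost allyl transfer) then releases all six phenols under neutral conditions and comes back to the route at 20.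

Step 13. Oxidative addition into the electron-rich aryl chloride may be slow in the presence of four free phenols. At the temperature then needed, base may open the 2-(4-hydroxyphenyl)dihydrofuran rings (retro-oxa-Michael to the quinone methide, then tautomerisation), which would erode C2/C3 and C2′/C3′. The fallback sets out from 23 and 24 and replaces the Heck reaction by a Suzuki–Miyaura coupling at 40 °C. Cross-metathesis of 24 with vinylboronic acid pinacol ester (Grubbs second-generation catalyst, CH2Cl2, 40 °C) should give (E)-2-[2-(2,4-dimethoxyphenyl)ethenyl]-4,4,5,5-tetramethyl-1,3,2-dioxaborolane F11. Coupling of F11 with 23 (XPhos Pd G3, aq. K3PO4, THF, 40 °C) should deliver the E-stilbene and comes back to the route at 25.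

**Further compounds**

F1 | step 12 | (2R,3R,2′R,3′R) enantiomer of 23 | Oc1ccc([C@@H]2Oc3cc(Cl)cc(O)c3[C@H]2c2cc(O)c3c(c2)O[C@@H](c2ccc(O)cc2)[C@@H]3c2cc(OC)cc(OC)c2)cc1
F2 | step 12 | (2S,3S,2′R,3′R) diastereomer of 23 | Oc1ccc([C@H]2Oc3cc(Cl)cc(O)c3[C@@H]2c2cc(O)c3c(c2)O[C@@H](c2ccc(O)cc2)[C@@H]3c2cc(OC)cc(OC)c2)cc1
F3 | step 12 | (2R,3R,2′S,3′S) diastereomer of 23 | Oc1ccc([C@@H]2Oc3cc(Cl)cc(O)c3[C@H]2c2cc(O)c3c(c2)O[C@H](c2ccc(O)cc2)[C@H]3c2cc(OC)cc(OC)c2)cc1
F4 | step 11 | (4-chloro-2,6-dihydroxyphenyl)[4-(3,5-dimethoxybenzoyl)-3,5-dihydroxyphenyl]methanone | Oc1cc(Cl)cc(O)c1C(=O)c1cc(O)c(C(=O)c2cc(OC)cc(OC)c2)c(O)c1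
F5 | step 11 | tetra-allyl ether of F4 | C=CCOc1cc(Cl)cc(OCC=C)c1C(=O)c1cc(OCC=C)c(C(=O)c2cc(OC)cc(OC)c2)c(OCC=C)c1
F6 | step 11 | 4-(allyloxy)benzyl alcohol | C=CCOc1ccc(CO)cc1
F7 | step 11 | 4-(allyloxy)benzyl chloride | C=CCOc1ccc(CCl)cc1
F8 | step 11 | [4-(allyloxy)benzyl]magnesium chloride | C=CCOc1ccc(C[Mg]Cl)cc1
F9 | step 11 | hexa-allyl bis(tertiary carbinol) (diastereomer mixture) | C=CCOc1cc(Cl)cc(OCC=C)c1C(O)(Cc1ccc(OCC=C)cc1)c1cc(OCC=C)c(C(O)(Cc2ccc(OCC=C)cc2)c2cc(OC)cc(OC)c2)c(OCC=C)c1
F10 | step 11 | hexa-allyl bis(triarylethylene) (E/Z mixture) | C=CCOc1cc(Cl)cc(OCC=C)c1C(=Cc1ccc(OCC=C)cc1)c1cc(OCC=C)c(C(=Cc2ccc(OCC=C)cc2)c2cc(OC)cc(OC)c2)c(OCC=C)c1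
F11 | step 13 | (E)-2-[2-(2,4-dimethoxyphenyl)ethenyl]-4,4,5,5-tetramethyl-1,3,2-dioxaborolane | COc1ccc(/C=C/B2OC(C)(C)C(C)(C)O2)c(OC)c1
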